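**Plan**
- Retrosynthesis: the C4′ O–CH2OMe and C7 O–CH3 bonds are cut first; ring A is then opened at C8–C8a, C5–C6, C7–C8 and C4a–C5 into a pyranonyl diazoketone and a prenyl-bearing siloxyalkyne. The diazoketone is cut at C3–C1′ (cross-coupling) and traced to kojic acid.
- Feature used: ring A is a pentasubstituted benzene (C5–OH, C6 prenyl, C7–O, C8–H) fused to pyranone ring C through C4a–C8a. A ketene (C5, C8) and an ynol ether (C6, C7) can build exactly this pattern on the C8a=C4a double bond of a pyranone whose C4a still carries hydrogen.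
- Forward: ring C is bought as kojic acid, ring B is attached by Suzuki coupling, and the CH2OH arm becomes the diazoketone. The siloxyalkyne comes from ester homologation. Ring A is closed last, followed by desilylative methylation and MOM removal.
- Stereochemistry: the target has no stereocentre and the prenyl olefin has no E/Z isomers, so nothing has to be set.

Key step: step 6

Assumption: 4-(methoxymethoxy)phenylboronic acid and ethyl 4-methylpent-3-enoate are taken as catalogue compounds; diazomethane is used as a pre-formed ethereal solution.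
Remark: ring-A atoms carry isoflavone numbering (C4a, C5–C8, C8a) throughout, also in the precursors.

**Step 1**
Reactants: 1 kojic acid
Product: 2 6-(hydroxymethyl)-4-oxo-4H-pyran-3-yl trifluoromethanesulfonate
Conditions: PhNTf2, Et3N, DMF, 0 → 25 °C
Reagents that add atoms: N-phenylbis(trifluoromethanesulfonimide), O=S(=O)(N(c1ccccc1)S(=O)(=O)C(F)(F)F)C(F)(F)F
Why: Chemoselective O-triflation: Et3N ionises only the acidic enol hydroxyl, and PhNTf2, a mild sulfonyl-transfer reagent that does not attack neutral aliphatic alcohols, turns that enolate into the enol triflate while the CH2OH group stays free.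

**Step 2**
Reactants: 2 6-(hydroxymethyl)-4-oxo-4H-pyran-3-yl trifluoromethanesulfonate; 3 4-(methoxymethoxy)phenylboronic acid
Product: 4 2-(hydroxymethyl)-5-[4-(methoxymethoxy)phenyl]-4H-pyran-4-one
Conditions: Pd(PPh3)4 (cat.), K3PO4, 1,4-dioxane/H2O, 80 °C
Reagents that add atoms: none
Why: Suzuki–Miyaura coupling: zerovalent palladium inserts readily into the C–OTf bond of the electron-poor enol triflate, and transmetallation and reductive elimination form the pyranone–aryl bond (C3–C1′ of the target) without interference from the free alcohol or the MOM ether.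

**Step 3**
Reactants: 4 2-(hydroxymethyl)-5-[4-(methoxymethoxy)phenyl]-4H-pyran-4-one
Product: 6 5-[4-(methoxymethoxy)phenyl]-4-oxo-4H-pyran-2-carboxylic acid, via pyranone-2-carbaldehyde 5 (not isolated)
Conditions: TEMPO (cat.), PhI(OAc)2, MeCN/H2O (1:1), 25 °C
Reagents that add atoms: water, O
Why: TEMPO/PhI(OAc)2 oxidation in aqueous acetonitrile: the oxoammonium species oxidises the primary alcohol to aldehyde 5, whose hydrate is oxidised on to the acid under nearly neutral conditions that spare the MOM acetal, the aryl ether ring and the pyranone.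

**Step 4**
Reactants: 6 5-[4-(methoxymethoxy)phenyl]-4-oxo-4H-pyran-2-carboxylic acid
Product: 8 2-(2-diazoacetyl)-5-[4-(methoxymethoxy)phenyl]-4H-pyran-4-one, via pyranone-2-carbonyl chloride 7 (not isolated)
Conditions: 1-chloro-N,N,2-trimethylprop-1-en-1-amine, CH2Cl2, 0 → 25 °C; then CH2N2 (excess), Et2O, 0 °C
Reagents that add atoms: diazomethane, C=[N+]=[N-]
Why: Acylation of diazomethane (first stage of the Arndt–Eistert sequence): the chloroenamine makes the acid chloride without releasing HCl, so the MOM ether is safe, and the acid chloride should acylate excess CH2N2 at 0 °C much faster than the dipole adds across the pyranone double bonds, the second equivalent removing HCl as CH3Cl.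

**Step 5**
Reactants: 9 ethyl 4-methylpent-3-enoate
Product: 12 triisopropyl[(5-methylhex-4-en-1-yn-1-yl)oxy]silane, via lithium dibromoenolate 10 (not isolated), via lithium ynolate 11 (not isolated)
Conditions: CH2Br2, lithium 2,2,6,6-tetramethylpiperidide (LiTMP, from the amine and n-BuLi), THF, −78 °C; then 9; then n-BuLi, −78 → 25 °C; then i-Pr3SiCl, −78 → 25 °C
Reagents that add atoms: dibromomethane, BrCBr; chlorotri(propan-2-yl)silane, CC(C)[Si](Cl)(C(C)C)C(C)C
Why: Kowalski ester homologation: LiCHBr2 adds to the ester carbonyl, the derived dibromoenolate 10 undergoes Br/Li exchange and 1,2-shift of the alkyl group to ynolate 11, and the bulky silyl chloride reacts at oxygen to give the siloxyalkyne.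

**Step 6**
Reactants: 8 2-(2-diazoacetyl)-5-[4-(methoxymethoxy)phenyl]-4H-pyran-4-one; 12 triisopropyl[(5-methylhex-4-en-1-yn-1-yl)oxy]silane
Product: 17 5-hydroxy-3-[4-(methoxymethoxy)phenyl]-6-(3-methylbut-2-enyl)-7-(triisopropylsilyloxy)chromen-4-one, via pyranonylketene 13 (not isolated), via siloxycyclobutenone 14 (not isolated), via dienylketene 15 (not isolated), via 4aH-chromene-4,5-dione tautomer 16 (not isolated)
Conditions: 12 (1.5 equiv), hν (LED, ca. 405 nm), degassed ClCH2CH2Cl, 25 °C; then 80 °C
Reagents that add atoms: none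
Why: Excitation of the diazoketone expels N2 and triggers Wolff rearrangement (the pyranone carbon C8a migrates to the former diazo carbon, forming C8–C8a), and the resulting ketene 13 adds [2+2] to the electron-rich siloxyalkyne (C5–C6 and C7–C8) to give cyclobutenone 14. At 80 °C 14 opens by four-electron electrocyclic cleavage to dienylketene 15, ring A closes by thermal six-electron disrotatory electrocyclisation of the ketene carbon C5 onto the pyranone CH carbon C4a, and the acidic C4a–H of dienone 16 shifts to oxygen to give the chelated C5 phenol. The closest known reaction type is the Danheiser benzannulation in its photochemical Wolff form, established for aryl, heteroaryl and alkenyl diazoketones with siloxyalkynes; the pyranone C8a=C4a bond plays the part of the alkenyl π bond here, and a 4-pyranone has not yet served in that role. No stereocentre is formed. The step needs regiocontrol in the [2+2] event, secured by the polarisation of the siloxyalkyne (its nucleophilic prenyl-bearing carbon bonds to the ketene carbonyl carbon, putting prenyl at C6 between the two oxygens and the silyloxy group at C7), and site control in the closure, secured because C4a is the only position next to the ketene-bearing carbon. Irradiation near 400 nm, where the diazo chromophore should be the main absorber, is chosen to keep the 4-pyranone and the product out of competing photochemistry, and the hydrogen-bonded C5 hydroxyl of 17 should be a poor trap for remaining ketene.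

**Step 7**
Reactants: 17 5-hydroxy-3-[4-(methoxymethoxy)phenyl]-6-(3-methylbut-2-enyl)-7-(triisopropylsilyloxy)chromen-4-one
Product: 19 5-hydroxy-7-methoxy-3-[4-(methoxymethoxy)phenyl]-6-(3-methylbut-2-enyl)chromen-4-one, via cesium C7 phenoxide 18 (not isolated)
Conditions: CsF, MeI, DMF, 25 °C
Reagents that add atoms: iodomethane, CI
Why: One-pot desilylation and Williamson methylation: fluoride cleaves the labile aryl O–Si bond at C7, the cesium phenoxide 18 is methylated at oxygen by MeI, and the C5 hydroxyl, held in a hydrogen bond to the C4 carbonyl and far less acidic, should remain free.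

**Step 8**
Reactants: 19 5-hydroxy-7-methoxy-3-[4-(methoxymethoxy)phenyl]-6-(3-methylbut-2-enyl)chromen-4-one
Product: 20 Gancaonin G
Conditions: HCl (cat., conc. aq.), MeOH, 25 → 40 °C
Reagents that add atoms: none
Why: Acid-catalysed acetal methanolysis of the aryl MOM ether: dilute HCl in methanol cleaves the O–CH2–O unit as dimethoxymethane, and keeping the acid dilute and the temperature low should prevent protonation of the prenyl olefin and chroman formation with the C5 hydroxyl.

**Compound list**
1 | kojic acid, 5-hydroxy-2-(hydroxymethyl)-4H-pyran-4-one | OCc1cc(=O)c(O)co1 | starting material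
2 | 6-(hydroxymethyl)-4-oxo-4H-pyran-3-yl trifluoromethanesulfonate | OCc1cc(=O)c(OS(=O)(=O)C(F)(F)F)co1 | intermediate
3 | 4-(methoxymethoxy)phenylboronic acid | COCOc1ccc(B(O)O)cc1 | starting material
4 | 2-(hydroxymethyl)-5-[4-(methoxymethoxy)phenyl]-4H-pyran-4-one | OCc1cc(=O)c(-c2ccc(OCOC)cc2)co1 | intermediate
5 | 5-[4-(methoxymethoxy)phenyl]-4-oxo-4H-pyran-2-carbaldehyde (not isolated) | O=Cc1cc(=O)c(-c2ccc(OCOC)cc2)co1 | intermediate
6 | 5-[4-(methoxymethoxy)phenyl]-4-oxo-4H-pyran-2-carboxylic acid | OC(=O)c1cc(=O)c(-c2ccc(OCOC)cc2)co1 | intermediate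
7 | 5-[4-(methoxymethoxy)phenyl]-4-oxo-4H-pyran-2-carbonyl chloride (not isolated) | ClC(=O)c1cc(=O)c(-c2ccc(OCOC)cc2)co1 | intermediate
8 | 2-(2-diazoacetyl)-5-[4-(methoxymethoxy)phenyl]-4H-pyran-4-one | [N-]=[N+]=CC(=O)c1cc(=O)c(-c2ccc(OCOC)cc2)co1 | intermediate
9 | ethyl 4-methylpent-3-enoate | CCOC(=O)CC=C(C)C | starting material
10 | lithium 1,1-dibromo-5-methylhexa-1,4-dien-2-olate (not isolated) | [Li+].[O-]C(CC=C(C)C)=C(Br)Br | intermediate
11 | lithium 5-methylhex-4-en-1-yn-1-olate (not isolated) | [Li+].[O-]C#CCC=C(C)C | intermediate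
12 | triisopropyl[(5-methylhex-4-en-1-yn-1-yl)oxy]silane | CC(C)=CCC#CO[Si](C(C)C)(C(C)C)C(C)C | intermediate
13 | 5-[4-(methoxymethoxy)phenyl]-2-(2-oxoethenyl)-4H-pyran-4-one, the pyranonylketene (not isolated) | O=C=Cc1cc(=O)c(-c2ccc(OCOC)cc2)co1 | intermediate
14 | 5-[4-(methoxymethoxy)phenyl]-2-[3-(3-methylbut-2-enyl)-4-oxo-2-(triisopropylsilyloxy)cyclobut-2-en-1-yl]-4H-pyran-4-one, racemic (not isolated) | O=C1C(CC=C(C)C)=C(O[Si](C(C)C)(C(C)C)C(C)C)C1c1cc(=O)c(-c2ccc(OCOC)cc2)co1 | intermediate
15 | 5-[4-(methoxymethoxy)phenyl]-2-[(1E)-3-(3-methylbut-2-enyl)-4-oxo-2-(triisopropylsilyloxy)buta-1,3-dien-1-yl]-4H-pyran-4-one, ketene arm cis to the pyranone (not isolated) | O=C=C(CC=C(C)C)/C(O[Si](C(C)C)(C(C)C)C(C)C)=C\c1cc(=O)c(-c2ccc(OCOC)cc2)co1 | intermediate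
16 | 3-[4-(methoxymethoxy)phenyl]-6-(3-methylbut-2-enyl)-7-(triisopropylsilyloxy)-4aH-chromene-4,5-dione, racemic (not isolated) | O=C1C(CC=C(C)C)=C(O[Si](C(C)C)(C(C)C)C(C)C)C=C2OC=C(c3ccc(OCOC)cc3)C(=O)C21 | intermediate
17 | 5-hydroxy-3-[4-(methoxymethoxy)phenyl]-6-(3-methylbut-2-enyl)-7-(triisopropylsilyloxy)chromen-4-one | CC(C)[Si](Oc1cc2occ(-c3ccc(OCOC)cc3)c(=O)c2c(O)c1CC=C(C)C)(C(C)C)C(C)C | intermediate
18 | cesium 5-hydroxy-3-[4-(methoxymethoxy)phenyl]-6-(3-methylbut-2-enyl)-4-oxochromen-7-olate (not isolated) | [Cs+].[O-]c1cc2occ(-c3ccc(OCOC)cc3)c(=O)c2c(O)c1CC=C(C)C | intermediate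
19 | 5-hydroxy-7-methoxy-3-[4-(methoxymethoxy)phenyl]-6-(3-methylbut-2-enyl)chromen-4-one | COc1cc2occ(-c3ccc(OCOC)cc3)c(=O)c2c(O)c1CC=C(C)C | intermediate
20 | Gancaonin G, 5-hydroxy-3-(4-hydroxyphenyl)-7-methoxy-6-(3-methylbut-2-enyl)chromen-4-one | COc1cc2occ(-c3ccc(O)cc3)c(=O)c2c(O)c1CC=C(C)C | target

**Step count**
Total: 8 steps. Longest linear sequence: 7 steps (1 → 2 → 4 → 6 → 8 → 17 → 19 → 20; steps 1, 2, 3, 4, 6, 7, 8), with step 5 as a one-step side branch.

**Steps most likely to fail**

1. Step 6. The light may be absorbed by the aryl-pyranone chromophore instead of the diazo group, leading to pyranone photoisomerisation. The photogenerated carbene or ketene may also be consumed by dimerisation before it meets the alkyne. The fallback sets out from 8 and returns at 17, and makes the ketene in the dark. Silver-catalysed Wolff rearrangement of 8 in wet THF (PhCO2Ag, Et3N, 25 °C) should give [5-[4-(methoxymethoxy)phenyl]-4-oxo-4H-pyran-2-yl]acetic acid F1. 1-Chloro-N,N,2-trimethylprop-1-en-1-amine converts it into [5-[4-(methoxymethoxy)phenyl]-4-oxo-4H-pyran-2-yl]acetyl chloride F2. Slow addition of Et3N to F2 and 12 in CH2Cl2 at 0 °C should generate ketene 13 by dehydrochlorination, which is trapped as cyclobutenone 14. Compound 14 is isolated and heated in toluene (80–110 °C) to pass through 15 and 16 to 17. The ring-forming bonds are the same; the ketene source changes from a photochemical to a base-induced one and the annulation is staged.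

2. Step 5. LiCHBr2 or LiTMP may deprotonate the doubly activated allylic α-position of 9 instead of adding to the carbonyl, and excess base may move the skipped double bond into conjugation at the ynolate stage. The fallback sets out from 9 and returns at 12 through ynolate 11, which is reached by oxidation of an acetylide. Reduction of 9 (i-Bu2AlH, CH2Cl2, −78 °C) should give 4-methylpent-3-enal F3. Dibromo-olefination (CBr4, PPh3, CH2Cl2, 0 °C) gives 1,1-dibromo-5-methylhexa-1,4-diene F4. Two equivalents of n-BuLi in THF at −78 °C convert it into (5-methylhex-4-en-1-yn-1-yl)lithium F5. Oxidation of F5 with LiOOt-Bu (from t-BuOOH and LiN(SiMe3)2, −78 → 0 °C) gives ynolate 11, which is silylated with i-Pr3SiCl to 12.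

3. Step 8. During acetal cleavage the acid may protonate the prenyl olefin, so that the C5 hydroxyl closes a chroman ring or methanol/HCl adds to the olefin. The fallback sets out from 19 and returns at 20, and does not hydrolyse the acetal with protic acid. Me3SiOTf (3 equiv) with 2,2′-bipyridyl in CH2Cl2 (0 → 25 °C) should exchange the aryl MOM ether for a silyl ether under base-buffered conditions and silylate the C5 hydroxyl. This gives 7-methoxy-6-(3-methylbut-2-enyl)-5-(trimethylsilyloxy)-3-[4-(trimethylsilyloxy)phenyl]chromen-4-one F6. Both silyl ethers of F6 are then cleaved with K2CO3 in MeOH at 25 °C to give 20, so the last bond cleavage becomes a mild basic desilylation.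

**Further compounds**
F1 | step 6 | [5-[4-(methoxymethoxy)phenyl]-4-oxo-4H-pyran-2-yl]acetic acid | OC(=O)Cc1cc(=O)c(-c2ccc(OCOC)cc2)co1
F2 | step 6 | [5-[4-(methoxymethoxy)phenyl]-4-oxo-4H-pyran-2-yl]acetyl chloride | ClC(=O)Cc1cc(=O)c(-c2ccc(OCOC)cc2)co1
F3 | step 5 | 4-methylpent-3-enal | CC(C)=CCC=O
F4 | step 5 | 1,1-dibromo-5-methylhexa-1,4-diene | CC(C)=CCC=C(Br)Br
F5 | step 5 | (5-methylhex-4-en-1-yn-1-yl)lithium | [Li]C#CCC=C(C)C
F6 | step 8 | 7-methoxy-6-(3-methylbut-2-enyl)-5-(trimethylsilyloxy)-3-[4-(trimethylsilyloxy)phenyl]chromen-4-one | COc1cc2occ(-c3ccc(O[Si](C)(C)C)cc3)c(=O)c2c(O[Si](C)(C)C)c1CC=C(C)C
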